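Early in the ash run, at 15.0 s, 30.0% of the starting material has gone in and the target reads 7.2% of the whole charge. At the end of the feed it reads 31.8%, and at 80.0 s the same. Ash is the flask asked about, followed so far; birch differs from it in its partner.

the same everywhere: starting material 0.20 M (fed, over 50 s)
- ash: second substrate 0.20 M; partner 0.14 M; free catalyst 1 mM; the very flask that is asked about, followed so far
- birch: second substrate 0.20 M; partner 0.28 M; free catalyst 1 mM; run made earlier
- flask: second substrate 0.200 M; partner 0.140 M; free catalyst 1.0 mM; time 6.0 min

- ash (time / s: target / %): 15.0: 7.2; 25.0: 15.1; 40.0: 25.9; 50.0: 31.8; 80.0: 31.8
- birch (time / min: target / %): 0.250: 9.4; 0.500: 21.7; 1.00: 49.3; 2.00: 49.3; 4.00: 48.4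

(each reading ± 1 percentage point)

- percentages count the whole charge, also what has not yet gone in

- the best time, 6.0 min at the latest, for target
- the amount of target, in percent of the starting material charged, at that time

Two chemists read these runs differently. The feed chemist says the feed is the clock: ash is flat after 50.0 s and birch reads 49.3% at both 1.00 min and 2.00 min, so starting material goes as it comes and the flask is finished with the feed.

The partner chemist answers that both runs had the same feed, yet birch levels higher than ash and holds more partner. Her reckoning, which is mine, is the balance of partner, the limiting reagent, charged at 0.140 M against 0.20 M of starting material. If each partner takes one starting material, at least 30.0% of the starting material remains once partner is gone.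

On ash's level, 45.4% of the partner charged ended as target; this share, target formed per partner charged, is the partner yield, and birch reads 35.2%. She commits to a peak near ash's level, past the end of the feed and before 80.0 s, with starting material left over.

The forecast takes the feed side, with 1 min (range 0.83 min to 1.6 min) and 32% (range 30.5% to 33.5%), on the ground that “the starting material is consumed almost as it is dosed”.

The flask peaks at 1.11 min with 32.6% of target.

    starting material + free catalyst ⇌ catalyst intermediate A (K = 4.20 /M, k = 140 /M/s)
    partner + catalyst intermediate A → free catalyst + target (k = 360 /M/s)
    second substrate + free catalyst ⇌ catalyst intermediate B (K = 4.60 /M, k = 230 /M/s)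
    partner + catalyst intermediate B → free catalyst + second product (k = 24.0 /M/s)
    starting material + partner → uncatalysed product (k = 0.160 /M/s)
    target + free catalyst ⇌ isomer of the product + free catalyst, rate k6*[free catalyst]*[target] forward; the back reaction follows from the equilibrium constant (K = 0.390, k = 9.90 /M/s)

At that time the flask still holds 49.9% of its starting material, while partner is down to 1.97% of its charge, so the partner chemist's balance stands. The partner yield of the flask at its peak is 46.6%, beside the 45.4% read on ash's level. Carried to the neighbour flask with 0.35 M of partner, that reading of 45.4% gives 79.4% of target, but the neighbour flask reaches less, 52.9%, a partner yield of 30.2%. That neighbour flask is the feed chemist's side of the charges: the fed starting material is the first to run out, with 0.019% left at 6.00 min.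

(The readings are simulated from invented constants; the scatter is artificial.)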